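## The problem

The target 30 is a trimeric acylphloroglucinol: three hexasubstituted benzene rings joined by two CH2 bridges. In the labels used here, the central ring B carries the (R)-2-methylbutanoyl group on B1, hydroxyls on B2, B4 and B6, and the bridges on B3 (to A1 of ring A) and B5 (to C1 of ring C). Rings A and C each carry OH on positions 2 and 6, methyl on 3, methoxy on 4 and an acyl group on 5: acetyl in ring A, 2-methylpropanoyl in ring C. Because the outer rings differ only in that acyl group, ring B bears two different arms, and bridge formation by reversible electrophilic one-carbon chemistry risks A–B–A, A–B–C and C–B–C mixtures and arm exchange. The only stereocentre is the α-carbon of the B1 acyl chain; nothing in the molecule can set it, it controls nothing, and as the α-carbon of an aryl ketone it can be lost by enolisation, so it is best bought and attached last. The groups that will not survive rough treatment are the seven phenols (oxidation under base and air), the CH2 bridges (retro-Friedel–Crafts cleavage in strong acid) and the A4 and C4 methoxy groups, which lie ortho to a ketone and are open to Lewis-acid demethylation. In each outer ring the methoxy group sits between the methyl and the acyl group, which simple alkylation of an acylmethylphloroglucinol does not deliver. The feature that makes the key step possible is the strict alternation in ring B of oxygen-bearing (B2, B4, B6) and carbon-bearing (B1, B3, B5) atoms: the ring divides into three two-carbon units, B4–B5, B6–B1 and B2–B3, each with one oxygen and two of them with one arm.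

## Retrosynthesis

**B1–acyl bond.** Cutting it last turns 30 into the heptaphenol 27 and (2R)-2-methylbutanoyl chloride 29, made from the commercial acid 28. B1 is the only aromatic C–H left in 27, so regiochemistry is not in question, and the stereocentre meets no reagent after it is attached. Acylating B1 earlier would send the stereocentre through later acid steps and would make B1 compete with A5. The forward reaction is a Friedel–Crafts acylation of a free 2,4-dialkylphloroglucinol and must run cold enough that neither the acylium ion nor the product ketone enolises.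

**Benzyl ethers.** 27 comes from 26 by cleavage of four O–benzyl bonds. Benzyl is chosen for the outer-ring hydroxyls because it withstands organolithium reagents, the thermal key step and metal-free acylation, and leaves under neutral conditions that spare the two methyl ethers.

**A5–acetyl bond.** Ring A cannot carry its ketone through the organolithium chemistry that makes the siloxyalkyne, so the acetyl group is cut next (26 from 25, 25 from 24, 24 from 23). In 23 both A5 and B1 are electron-rich C–H positions. Acetylating the three ring B hydroxyls (24) switches ring B off, the acylation then finds only A5 (25), and methanolysis returns the triol 26. Acylating with ring B free would require discrimination between two activated rings.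

**Ring B oxygens.** 23 follows from the key-step product 21 by acidolysis of the tert-butyl ether and fluoride cleavage of the silyl ether. The three oxygens emerge differentiated from the ring construction, but the target does not need the difference, so both are simply freed.

**Ring B.** Bonds B5–B6, B3–B4 and B1–B2 are cut, which leads from 21 to three components: the acid chloride 10 (as its ketene 19, carrying B4, B5 and the ring C arm), tert-butoxyethyne 18 (B6, B1) and the siloxyalkyne 14 (B2, B3 and the ring A arm). Against bridge-by-bridge electrophilic coupling this cut has each arm fixed in its own component and makes ring B irreversibly. The price is that the ketene–ynol ether cycloaddition and the benzannulation of the resulting cyclobutenone 20 have not been run as one operation. Both (2+2) events must be regioselective.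

**The two arms.** 10 is simplified through the acid 9 and the keto ester 8 to the ester 7 (cut: C5–acyl bond of ring C). 14 is traced through the ynolate 13 and the dibromo ester 12 to the same ester 7. Using the ester's own two chain carbons for the ynolate avoids a separate one-carbon homologation to an arylacetate and removes the acidic α-hydrogens before any organolithium is added. One intermediate thus serves both arms.

**The common ester and the alkyne.** 7 comes from the enoate 6 and this from the aldehyde 5 (C=C cut), whose formyl carbon becomes the bridge carbon. 5 goes back through 4 and 3 to 2-methylphloroglucinol 1: formylation at one of two equivalent positions, methylation of the hydroxyl para to the formyl group (which ends up between methyl and the future acyl site) and benzylation. 18 is made from trichloroethene 15.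

## Roads not taken

Alternative 1: Ring A is cut across A3–A4 and A5–A6 into 1-methoxy-1,3-bis(trimethylsilyloxy)penta-1,3-diene A2 and 4-methoxybut-3-yn-2-one A3. The forward step is a (4+2) cycloaddition followed by elimination from the acetal carbon and desilylation, giving the ring A monomer 1-(4,6-dihydroxy-2-methoxy-3-methylphenyl)ethan-1-one A1.
- Merits: polarisation of both partners sets methyl, methoxy and acetyl in the right order in one step, and the ketone is present from the start. In this respect it is better than the chosen plan, which must add the acetyl group late (step 15) behind a protection of ring B.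
- Weak points: only an outer ring is made. The trimer must still be built by linking A1, an isobutyryl analogue and a ring B triol with a one-carbon electrophile, which is the reversible chemistry that gives mixed trimers. A3 is also a push–pull alkyne and a sluggish dienophile.
- Comparison: the chosen plan sets against the early ketone an irreversible ring B construction that places each arm once.

Alternative 2: Ring C is cut across C1–C2 and C5–C6 into the ester enolate of methyl 3-[2,4,6-tris(benzyloxy)phenyl]propanoate A6 and 4-methoxy-3-methyl-6-(propan-2-yl)-2H-pyran-2-one A5. The enolate adds to the lactone carbonyl, the ring opens to a dienolate, and Claisen closure onto the ester gives A4, ring C complete and already bridged to a protected ring B.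
- Merits: one bridge is made without electrophilic methylene chemistry, and ring C arrives with ketone, methoxy and methyl in place. For that ring it is at least as good as the chosen plan.
- Weak points: ester enolates also add to pyranones at C6, and the 4-methoxy group makes the lactone a poorly electrophilic vinylogous carbonate. The ring A arm and the B1 acyl group still have to be attached to A4, the former by the classical coupling with its exchange problem.
- Comparison: the chosen plan makes both bridges' attachments in a single ring construction and differentiates the arms by construction.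

Alternative 3: An outer-ring monomer is cut across C1–C6 and C2–C3 into 3-methoxy-2-methylcyclobut-2-en-1-one A8 and the siloxyalkyne tert-butyl(dimethyl){[3-(tri(propan-2-yl)silyloxy)prop-2-yn-1-yl]oxy}silane A9. Heating gives the phenol A7 by the two-component Danheiser benzannulation.
- Merits: this key step is the established form of the reaction and is better precedented than step 12. It delivers OH, OSi and OMe differentiated, the methoxy group in the right place and a CH2O handle for bridging, and one intermediate could serve both outer rings.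
- Weak points: it again makes only a monomer. C5 must still be acylated, and two different monomers must then be attached to ring B by electrophilic benzylation, with the mono/bis and exchange problems. The step count grows with two monomer lines plus couplings.
- Comparison: against the better precedent the chosen plan sets convergence (one ring-forming event joins all three rings) and freedom from bridge equilibria. It pays with an untested telescoped operation and a late acetylation.

Key step: step 12

Assumption: (2R)-2-methylbutanoic acid 28 is taken to be available in high enantiomeric purity; the route carries the stereocentre over from it and does not create it.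

## Route

Step 1
Reactants: 1 2-methylbenzene-1,3,5-triol (2-methylphloroglucinol)
Product: 3 2,4,6-trihydroxy-3-methylbenzaldehyde, via iminium chloride 2 (not isolated)
Conditions: POCl3 (1.1 equiv), DMF, EtOAc, 0 °C → rt; then H2O, 60 °C
Reagents that add atoms: N,N-dimethylformamide, CN(C)C=O; water, O
Why: Vilsmeier–Haack formylation of an electron-rich phenol; the two free ring positions of 1 are equivalent, so a single aldehyde results, and one equivalent of the chloroiminium reagent limits diformylation. The iminium salt 2 is hydrolysed on aqueous warming.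

Step 2
Reactants: 3 2,4,6-trihydroxy-3-methylbenzaldehyde
Product: 4 2,6-dihydroxy-4-methoxy-3-methylbenzaldehyde
Conditions: Me2SO4 (1.0 equiv), K2CO3 (1.0 equiv), acetone, 0 °C → rt
Reagents that add atoms: dimethyl sulfate, COS(=O)(=O)OC
Why: Williamson etherification under acidity control: the hydroxyl para to the formyl group is the most acidic and cannot hydrogen-bond to the carbonyl, so one equivalent of base and of a hard methyl donor should etherify it in preference to the ortho hydroxyls and to carbon. This puts the methoxy group next to the methyl group, as rings A and C require.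

Step 3
Reactants: 4 2,6-dihydroxy-4-methoxy-3-methylbenzaldehyde
Product: 5 2,6-bis(benzyloxy)-4-methoxy-3-methylbenzaldehyde
Conditions: BnBr (2.5 equiv), K2CO3, Bu4NI (cat.), DMF, 70 °C
Reagents that add atoms: benzyl bromide, BrCc1ccccc1
Why: Williamson benzylation of the two carbonyl-bonded hydroxyls, which needs a polar solvent and warming; benzyl ethers tolerate every later step up to the hydrogenolysis.

Step 4
Reactants: 5 2,6-bis(benzyloxy)-4-methoxy-3-methylbenzaldehyde
Product: 6 ethyl (2E)-3-[2,6-bis(benzyloxy)-4-methoxy-3-methylphenyl]prop-2-enoate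
Conditions: (EtO)2P(O)CH2CO2Et, NaH, THF, 0 °C → reflux
Reagents that add atoms: triethyl phosphonoacetate, CCOC(=O)CP(=O)(OCC)OCC
Why: Horner–Wadsworth–Emmons olefination; the stabilised phosphonate anion adds even to the di-ortho-substituted aldehyde and gives the E-enoate, whose geometry is of no consequence after the next step.

Step 5
Reactants: 6 ethyl (2E)-3-[2,6-bis(benzyloxy)-4-methoxy-3-methylphenyl]prop-2-enoate
Product: 7 ethyl 3-[2,6-bis(benzyloxy)-4-methoxy-3-methylphenyl]propanoate
Conditions: NaBH4, NiCl2·6H2O (cat.), MeOH/THF, 0 °C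
Reagents that add atoms: none
Why: Conjugate reduction of a cinnamate by nickel boride generated from NaBH4 and NiCl2; aryl benzyl ethers and the ester are not touched, which a palladium-catalysed hydrogenation could not promise.

Step 6
Reactants: 7 ethyl 3-[2,6-bis(benzyloxy)-4-methoxy-3-methylphenyl]propanoate
Product: 8 ethyl 3-[2,6-bis(benzyloxy)-4-methoxy-3-methyl-5-(2-methylpropanoyl)phenyl]propanoate
Conditions: i-PrCO2H, (CF3CO)2O, H3PO4 (cat.), CH2Cl2, 0 °C → rt
Reagents that add atoms: 2-methylpropanoic acid, CC(C)C(=O)O
Why: Friedel–Crafts acylation by the mixed carboxylic–trifluoroacetic anhydride; C5 is the only free ring position and is activated by three alkoxy groups. The metal-free conditions spare the benzyl ethers and the ortho methoxy group, which a chelating Lewis acid would cleave.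

Step 7
Reactants: 8 ethyl 3-[2,6-bis(benzyloxy)-4-methoxy-3-methyl-5-(2-methylpropanoyl)phenyl]propanoate
Product: 9 3-[2,6-bis(benzyloxy)-4-methoxy-3-methyl-5-(2-methylpropanoyl)phenyl]propanoic acid
Conditions: LiOH·H2O, THF/MeOH/H2O, rt; then 1 M HCl
Reagents that add atoms: lithium hydroxide, [Li+].[OH-]
Why: Saponification of an unhindered ethyl ester; the twisted, di-ortho-substituted aryl ketone is inert to hydroxide.

Step 8
Reactants: 9 3-[2,6-bis(benzyloxy)-4-methoxy-3-methyl-5-(2-methylpropanoyl)phenyl]propanoic acid
Product: 10 3-[2,6-bis(benzyloxy)-4-methoxy-3-methyl-5-(2-methylpropanoyl)phenyl]propanoyl chloride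
Conditions: (COCl)2, DMF (cat.), CH2Cl2, 0 °C → rt; evaporate, use crude
Reagents that add atoms: oxalyl chloride, O=C(Cl)C(Cl)=O
Why: Acid chloride formation through the catalytic chloroiminium species; ring C has no free position, so neither formylation nor intramolecular acylation can intervene.

Step 9
Reactants: 7 ethyl 3-[2,6-bis(benzyloxy)-4-methoxy-3-methylphenyl]propanoate
Product: 12 ethyl 2,2-dibromo-3-[2,6-bis(benzyloxy)-4-methoxy-3-methylphenyl]propanoate, via monobromo ester 11 (not isolated)
Conditions: LiN(i-Pr)2 (1.1 equiv), THF, −78 °C; BrCCl2CCl2Br; then LiN(i-Pr)2 (1.2 equiv); BrCCl2CCl2Br, −78 °C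
Reagents that add atoms: 1,2-dibromo-1,1,2,2-tetrachloroethane, BrC(Cl)(Cl)C(Cl)(Cl)Br
Why: Two successive brominations of the ester lithium enolate with a positive-bromine donor; the monobromide 11 is more acidic than 7 and is deprotonated cleanly at −78 °C. Removing both α-hydrogens prepares the ester for ynolate formation.

Step 10
Reactants: 12 ethyl 2,2-dibromo-3-[2,6-bis(benzyloxy)-4-methoxy-3-methylphenyl]propanoate
Product: 14 {[3-(2,6-bis(benzyloxy)-4-methoxy-3-methylphenyl)prop-1-yn-1-yl]oxy}tri(propan-2-yl)silane, via lithium ynolate 13 (not isolated)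
Conditions: t-BuLi (4.0 equiv), THF, −78 → 0 °C; then i-Pr3SiCl, −78 °C → rt; NEt3-deactivated silica
Reagents that add atoms: chlorotri(propan-2-yl)silane, CC(C)[Si](Cl)(C(C)C)C(C)C
Why: Ynolate formation from an α,α-dibromo ester by double bromine–lithium exchange and loss of ethoxide, then O-silylation, which bulky silyl chlorides give with ynolates (small ones silylate carbon). Exchange at −78 °C is much faster than attack of t-BuLi on benzyl ethers.

Step 11
Reactants: 15 trichloroethene
Product: 18 tert-butoxyethyne, via dichlorovinyl ether 16 (not isolated), via lithium acetylide 17 (not isolated)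
Conditions: KOt-Bu, THF, −20 °C → rt; then n-BuLi (2.2 equiv), −78 → −40 °C; MeOH, −78 °C; cold distillation
Reagents that add atoms: potassium tert-butoxide, CC(C)(C)[O-].[K+]
Why: Elimination of HCl from 15 and addition of tert-butoxide to the dichloroethyne formed give the dichlorovinyl ether 16; two equivalents of n-BuLi then eliminate HCl and exchange the remaining chlorine to the acetylide 17, which methanol protonates. The product is volatile and loses 2-methylpropene on warming, so it is kept cold and used soon.

Step 12
Reactants: 10 3-[2,6-bis(benzyloxy)-4-methoxy-3-methyl-5-(2-methylpropanoyl)phenyl]propanoyl chloride; 18 tert-butoxyethyne; 14 {[3-(2,6-bis(benzyloxy)-4-methoxy-3-methylphenyl)prop-1-yn-1-yl]oxy}tri(propan-2-yl)silane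
Product: 21 2-{[2,6-bis(benzyloxy)-4-methoxy-3-methylphenyl]methyl}-6-{[2,6-bis(benzyloxy)-4-methoxy-3-methyl-5-(2-methylpropanoyl)phenyl]methyl}-5-tert-butoxy-3-{[tri(propan-2-yl)silyl]oxy}phenol, via ketene 19 (not isolated), via cyclobutenone 20 (not isolated)
Conditions: 10 added slowly to 18 (3 equiv), NEt3 (1.3 equiv), toluene, 0 °C → rt; filter, strip excess 18; then 14 (1.0 equiv), toluene, 80 → 110 °C
Reagents that add atoms: none
Why: Proposed new method: Dehydrochlorination of 10 by NEt3 gives the aldoketene 19, whose carbonyl carbon bonds to the nucleophilic β-carbon of 18 and whose α-carbon bonds to the oxygen-bearing carbon in a (2+2) cycloaddition, so that 20 carries the arm on C4 next to the tert-butoxy carbon (bond B5–B6). On heating, 20 opens by 4π electrocyclisation to a vinylketene, which adds 14 in a second, equally polarised (2+2): the ketene carbonyl carbon bonds to the alkyne carbon bearing the ring A arm (B3–B4) and the ketene α-carbon to the siloxy carbon (B1–B2). The resulting 2-vinylcyclobutenone opens again, and the dienylketene closes ring B by thermal disrotatory 6π electrocyclisation, re-forming B4–B5, and tautomerises to the phenol. The closest known reactions are the (2+2) cycloaddition of ketenes with alkoxy- and siloxyalkynes to 3-oxycyclobutenones and the Danheiser benzannulation of cyclobutenones with siloxyalkynes; new here are their telescoping into one three-component operation and the use of a 3-alkoxy-4-alkylcyclobutenone made in the flask. No stereocentre is created in 21: C4 of 20 is racemic and becomes aromatic. The selectivity needed is regiochemical in both (2+2) events, and the strong polarisation of the two ynol ethers secures it, placing the oxygens 1,3,5 and each arm on its own carbon. Chemoselectivity rests on the order of addition: the excess of 18, which suppresses ketene dimerisation, is removed with the ammonium salt before 14 is added, so the vinylketene meets only the siloxyalkyne, and neither arm has a free ring position for intramolecular acylation.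

Step 13
Reactants: 21 the ring B phenol of step 12
Product: 23 2-{[2,6-bis(benzyloxy)-4-methoxy-3-methylphenyl]methyl}-4-{[2,6-bis(benzyloxy)-4-methoxy-3-methyl-5-(2-methylpropanoyl)phenyl]methyl}benzene-1,3,5-triol, via silyl ether diol 22 (not isolated)
Conditions: CF3CO2H (10% v/v), 1,3-dimethoxybenzene, CH2Cl2, 0 °C; evaporate; then Bu4NF, AcOH, THF, 0 °C (argon)
Reagents that add atoms: none
Why: Acidolysis of the aryl tert-butyl ether (the cation leaves as 2-methylpropene, the arene scavenger taking up any that lingers) and fluoride cleavage of the aryl silyl ether. Short exposure to dilute acid at 0 °C is chosen so that protonolysis of the CH2 bridges cannot compete, and acetic acid buffers the phenoxide against air oxidation.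

Step 14
Reactants: 23 the ring B triol of step 13
Product: 24 2-{[2,6-bis(benzyloxy)-4-methoxy-3-methylphenyl]methyl}-4-{[2,6-bis(benzyloxy)-4-methoxy-3-methyl-5-(2-methylpropanoyl)phenyl]methyl}benzene-1,3,5-triyl triacetate
Conditions: Ac2O, pyridine, DMAP (cat.), CH2Cl2, 0 °C → rt
Reagents that add atoms: acetic anhydride, CC(=O)OC(C)=O
Why: DMAP-catalysed acyl transfer esterifies all three ring B hydroxyls, including the flanked B4 hydroxyl; the triacetate is no longer a Friedel–Crafts nucleophile.

Step 15
Reactants: 24 the triacetate of step 14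
Product: 25 2-{[3-acetyl-2,6-bis(benzyloxy)-4-methoxy-5-methylphenyl]methyl}-4-{[2,6-bis(benzyloxy)-4-methoxy-3-methyl-5-(2-methylpropanoyl)phenyl]methyl}benzene-1,3,5-triyl triacetate
Conditions: AcOH, (CF3CO)2O, H3PO4 (cat.), CH2Cl2, 0 °C → rt
Reagents that add atoms: acetic acid, CC(=O)O
Why: Friedel–Crafts acylation by acetyl trifluoroacetate, the same metal-free method as in step 6. With ring B deactivated as its triacetate and ring C fully substituted, A5 (ortho to OMe and OBn, para to OBn) is the only reactive aromatic C–H.

Step 16
Reactants: 25 the acetylated triacetate of step 15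
Product: 26 2-{[3-acetyl-2,6-bis(benzyloxy)-4-methoxy-5-methylphenyl]methyl}-4-{[2,6-bis(benzyloxy)-4-methoxy-3-methyl-5-(2-methylpropanoyl)phenyl]methyl}benzene-1,3,5-triol
Conditions: K2CO3 (cat.), degassed MeOH/THF, 0 °C → rt (argon); AcOH quench
Reagents that add atoms: none
Why: Base-catalysed transesterification of aryl acetates with methanol; exclusion of air protects the electron-rich triol, and the hindered aryl ketones and the benzyl ethers are inert.

Step 17
Reactants: 26 the tetrabenzyl triol of step 16
Product: 27 2-[(3-acetyl-2,6-dihydroxy-4-methoxy-5-methylphenyl)methyl]-4-{[2,6-dihydroxy-4-methoxy-3-methyl-5-(2-methylpropanoyl)phenyl]methyl}benzene-1,3,5-triol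
Conditions: H2 (1 atm), 10% Pd/C, EtOAc/MeOH, rt
Reagents that add atoms: none
Why: Hydrogenolysis of the four aryl benzyl ethers over palladium under neutral conditions; the aryl ketones, which become hydrogen-bonded to the new ortho hydroxyls, and the methyl ethers should remain.

Step 18
Reactants: 27 the heptaphenol of step 17; 28 (2R)-2-methylbutanoic acid
Product: 30 (2R)-1-{3-[(3-acetyl-2,6-dihydroxy-4-methoxy-5-methylphenyl)methyl]-5-{[2,6-dihydroxy-4-methoxy-3-methyl-5-(2-methylpropanoyl)phenyl]methyl}-2,4,6-trihydroxyphenyl}-2-methylbutan-1-one, via acid chloride 29 (not isolated)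
Conditions: 28, (COCl)2, DMF (cat.), CH2Cl2, 0 °C → rt; then 27, AlCl3, PhNO2/CH2Cl2, 0 °C → rt; 1 M HCl
Reagents that add atoms: none
Why: Friedel–Crafts acylation of a free phloroglucinol, the standard entry to acylphloroglucinols: B1 is the only aromatic C–H of 27 and lies ortho and para to three aluminium phenoxides, so C-acylation there is expected. The stereocentre comes unchanged from 28 (chloride formation without base, acylation at or below room temperature) and no later step can disturb it. The methoxy groups are shielded because each ketone is chelated to its ortho phenoxide.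

## Compound list

1 | 2-methylbenzene-1,3,5-triol (2-methylphloroglucinol) | Cc1c(O)cc(O)cc1O | starting material
2 | N-methyl-N-[(2,4,6-trihydroxy-3-methylphenyl)methylidene]methanaminium chloride | C[N+](C)=Cc1c(O)c(C)c(O)cc1O.[Cl-] | intermediate
3 | 2,4,6-trihydroxy-3-methylbenzaldehyde | O=Cc1c(O)c(C)c(O)cc1O | intermediate
4 | 2,6-dihydroxy-4-methoxy-3-methylbenzaldehyde | O=Cc1c(O)c(C)c(OC)cc1O | intermediate
5 | 2,6-bis(benzyloxy)-4-methoxy-3-methylbenzaldehyde | O=Cc1c(OCc2ccccc2)c(C)c(OC)cc1OCc1ccccc1 | intermediate
6 | ethyl (2E)-3-[2,6-bis(benzyloxy)-4-methoxy-3-methylphenyl]prop-2-enoate | CCOC(=O)/C=C/c1c(OCc2ccccc2)c(C)c(OC)cc1OCc1ccccc1 | intermediate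
7 | ethyl 3-[2,6-bis(benzyloxy)-4-methoxy-3-methylphenyl]propanoate | CCOC(=O)CCc1c(OCc2ccccc2)c(C)c(OC)cc1OCc1ccccc1 | intermediate
8 | ethyl 3-[2,6-bis(benzyloxy)-4-methoxy-3-methyl-5-(2-methylpropanoyl)phenyl]propanoate | CCOC(=O)CCc1c(OCc2ccccc2)c(C)c(OC)c(C(=O)C(C)C)c1OCc1ccccc1 | intermediate
9 | 3-[2,6-bis(benzyloxy)-4-methoxy-3-methyl-5-(2-methylpropanoyl)phenyl]propanoic acid | OC(=O)CCc1c(OCc2ccccc2)c(C)c(OC)c(C(=O)C(C)C)c1OCc1ccccc1 | intermediate
10 | 3-[2,6-bis(benzyloxy)-4-methoxy-3-methyl-5-(2-methylpropanoyl)phenyl]propanoyl chloride | O=C(Cl)CCc1c(OCc2ccccc2)c(C)c(OC)c(C(=O)C(C)C)c1OCc1ccccc1 | intermediate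
11 | ethyl 2-bromo-3-[2,6-bis(benzyloxy)-4-methoxy-3-methylphenyl]propanoate (racemic) | CCOC(=O)C(Br)Cc1c(OCc2ccccc2)c(C)c(OC)cc1OCc1ccccc1 | intermediate
12 | ethyl 2,2-dibromo-3-[2,6-bis(benzyloxy)-4-methoxy-3-methylphenyl]propanoate | CCOC(=O)C(Br)(Br)Cc1c(OCc2ccccc2)c(C)c(OC)cc1OCc1ccccc1 | intermediate
13 | lithium 3-[2,6-bis(benzyloxy)-4-methoxy-3-methylphenyl]prop-1-yn-1-olate | [Li+].[O-]C#CCc1c(OCc2ccccc2)c(C)c(OC)cc1OCc1ccccc1 | intermediate
14 | {[3-(2,6-bis(benzyloxy)-4-methoxy-3-methylphenyl)prop-1-yn-1-yl]oxy}tri(propan-2-yl)silane | CC(C)[Si](OC#CCc1c(OCc2ccccc2)c(C)c(OC)cc1OCc1ccccc1)(C(C)C)C(C)C | intermediate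
15 | trichloroethene | ClC=C(Cl)Cl | starting material
16 | 2-{[(E)-1,2-dichloroethenyl]oxy}-2-methylpropane | CC(C)(C)O/C(Cl)=C\Cl | intermediate
17 | lithium 2-tert-butoxyethyn-1-ide | [Li+].[C-]#COC(C)(C)C | intermediate
18 | tert-butoxyethyne | CC(C)(C)OC#C | intermediate
19 | 3-[2,6-bis(benzyloxy)-4-methoxy-3-methyl-5-(2-methylpropanoyl)phenyl]prop-1-en-1-one (ketene) | O=C=CCc1c(OCc2ccccc2)c(C)c(OC)c(C(=O)C(C)C)c1OCc1ccccc1 | intermediate
20 | 4-{[2,6-bis(benzyloxy)-4-methoxy-3-methyl-5-(2-methylpropanoyl)phenyl]methyl}-3-tert-butoxycyclobut-2-en-1-one (racemic) | O=C1C=C(OC(C)(C)C)C1Cc2c(OCc3ccccc3)c(C)c(OC)c(C(=O)C(C)C)c2OCc2ccccc2 | intermediate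
21 | 2-{[2,6-bis(benzyloxy)-4-methoxy-3-methylphenyl]methyl}-6-{[2,6-bis(benzyloxy)-4-methoxy-3-methyl-5-(2-methylpropanoyl)phenyl]methyl}-5-tert-butoxy-3-{[tri(propan-2-yl)silyl]oxy}phenol | Oc1c(Cc2c(OCc3ccccc3)c(C)c(OC)c(C(=O)C(C)C)c2OCc2ccccc2)c(OC(C)(C)C)cc(O[Si](C(C)C)(C(C)C)C(C)C)c1Cc1c(OCc2ccccc2)c(C)c(OC)cc1OCc1ccccc1 | intermediate
22 | 4-{[2,6-bis(benzyloxy)-4-methoxy-3-methylphenyl]methyl}-2-{[2,6-bis(benzyloxy)-4-methoxy-3-methyl-5-(2-methylpropanoyl)phenyl]methyl}-5-{[tri(propan-2-yl)silyl]oxy}benzene-1,3-diol | Oc1c(Cc2c(OCc3ccccc3)c(C)c(OC)c(C(=O)C(C)C)c2OCc2ccccc2)c(O)cc(O[Si](C(C)C)(C(C)C)C(C)C)c1Cc1c(OCc2ccccc2)c(C)c(OC)cc1OCc1ccccc1 | intermediate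
23 | 2-{[2,6-bis(benzyloxy)-4-methoxy-3-methylphenyl]methyl}-4-{[2,6-bis(benzyloxy)-4-methoxy-3-methyl-5-(2-methylpropanoyl)phenyl]methyl}benzene-1,3,5-triol | Oc1c(Cc2c(OCc3ccccc3)c(C)c(OC)c(C(=O)C(C)C)c2OCc2ccccc2)c(O)cc(O)c1Cc1c(OCc2ccccc2)c(C)c(OC)cc1OCc1ccccc1 | intermediate
24 | 2-{[2,6-bis(benzyloxy)-4-methoxy-3-methylphenyl]methyl}-4-{[2,6-bis(benzyloxy)-4-methoxy-3-methyl-5-(2-methylpropanoyl)phenyl]methyl}benzene-1,3,5-triyl triacetate | CC(=O)Oc1c(Cc2c(OCc3ccccc3)c(C)c(OC)c(C(=O)C(C)C)c2OCc2ccccc2)c(OC(C)=O)cc(OC(C)=O)c1Cc1c(OCc2ccccc2)c(C)c(OC)cc1OCc1ccccc1 | intermediate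
25 | 2-{[3-acetyl-2,6-bis(benzyloxy)-4-methoxy-5-methylphenyl]methyl}-4-{[2,6-bis(benzyloxy)-4-methoxy-3-methyl-5-(2-methylpropanoyl)phenyl]methyl}benzene-1,3,5-triyl triacetate | CC(=O)Oc1c(Cc2c(OCc3ccccc3)c(C)c(OC)c(C(=O)C(C)C)c2OCc2ccccc2)c(OC(C)=O)cc(OC(C)=O)c1Cc1c(OCc2ccccc2)c(C)c(OC)c(C(C)=O)c1OCc1ccccc1 | intermediate
26 | 2-{[3-acetyl-2,6-bis(benzyloxy)-4-methoxy-5-methylphenyl]methyl}-4-{[2,6-bis(benzyloxy)-4-methoxy-3-methyl-5-(2-methylpropanoyl)phenyl]methyl}benzene-1,3,5-triol | Oc1c(Cc2c(OCc3ccccc3)c(C)c(OC)c(C(=O)C(C)C)c2OCc2ccccc2)c(O)cc(O)c1Cc1c(OCc2ccccc2)c(C)c(OC)c(C(C)=O)c1OCc1ccccc1 | intermediate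
27 | 2-[(3-acetyl-2,6-dihydroxy-4-methoxy-5-methylphenyl)methyl]-4-{[2,6-dihydroxy-4-methoxy-3-methyl-5-(2-methylpropanoyl)phenyl]methyl}benzene-1,3,5-triol | Oc1c(Cc2c(O)c(C)c(OC)c(C(=O)C(C)C)c2O)c(O)cc(O)c1Cc1c(O)c(C)c(OC)c(C(C)=O)c1O | intermediate
28 | (2R)-2-methylbutanoic acid | CC[C@@H](C)C(=O)O | starting material
29 | (2R)-2-methylbutanoyl chloride | CC[C@@H](C)C(Cl)=O | intermediate
30 | (2R)-1-{3-[(3-acetyl-2,6-dihydroxy-4-methoxy-5-methylphenyl)methyl]-5-{[2,6-dihydroxy-4-methoxy-3-methyl-5-(2-methylpropanoyl)phenyl]methyl}-2,4,6-trihydroxyphenyl}-2-methylbutan-1-one | CC[C@@H](C)C(=O)c1c(O)c(Cc2c(O)c(C)c(OC)c(C(C)=O)c2O)c(O)c(Cc2c(O)c(C)c(OC)c(C(=O)C(C)C)c2O)c1O | target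

## Step count and least certain steps

Total: 18 steps. Longest linear sequence: 15 steps (steps 1–8 and 12–18); the siloxyalkyne branch (steps 9, 10) and the alkyne (step 11) are side branches.

**Step 12 (key step, the new method).**
- What may go wrong: dimerisation of the aldoketene may outrun its cycloaddition; the 3-alkoxycyclobutenone may open only at temperatures where the tert-butyl enol ether loses 2-methylpropene or the siloxyalkyne degrades; residual 18 may intercept the vinylketene.
- Fallback: known electrophilic benzylation chemistry, setting out from aldehyde 5 and returning at triol 23. NaBH4 reduction of 5 would give [2,6-bis(benzyloxy)-4-methoxy-3-methylphenyl]methanol F1. With a catalytic sulfonic acid this benzylic alcohol alkylates an excess of commercial benzene-1,3,5-triol to 2-{[2,6-bis(benzyloxy)-4-methoxy-3-methylphenyl]methyl}benzene-1,3,5-triol F2. Acetylation gives 2-{[2,6-bis(benzyloxy)-4-methoxy-3-methylphenyl]methyl}benzene-1,3,5-triyl triacetate F3, and mixed-anhydride acylation as in step 6 gives 2-{[2,6-bis(benzyloxy)-4-methoxy-3-methyl-5-(2-methylpropanoyl)phenyl]methyl}benzene-1,3,5-triyl triacetate F4. Methanolysis gives 1-[2,4-bis(benzyloxy)-6-methoxy-5-methyl-3-[(2,4,6-trihydroxyphenyl)methyl]phenyl]-2-methylpropan-1-one F5, and a second acid-catalysed benzylation with F1 gives 23. The price is the over-alkylation and arm exchange that the key step was designed to avoid.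

**Step 18.**
- What may go wrong: partial epimerisation by enolisation of the aluminium-bound ketone or of the acylium ion; O-acylation; acid-induced exchange of the CH2 bridges; air oxidation of 27 during handling.
- Fallback: metal-free acylation of an ether instead of Lewis-acid acylation of a phenol, setting out from 26 and returning at 30. Benzylation of the three ring B hydroxyls (BnBr, K2CO3, DMF) would give the tri-O-benzyl ether of 26 F6. Acylation of B1 with 28 and trifluoroacetic anhydride (as in steps 6 and 15; B1 is then flanked by two benzyloxy groups as C5 was) would give the heptabenzyl ether of 30 F7, and hydrogenolysis over Pd/C gives 30. Its own weak point is competing C-benzylation of the ring B triol.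

**Step 15.**
- What may go wrong: slow acylation at the flanked A5 position, with loss of benzyl groups or trifluoroacetylation on prolonged exposure.
- Fallback: cross-coupling in place of electrophilic acylation, setting out from 24 and returning at 25. Bromination with N-bromosuccinimide at A5 would give the A5-bromo triacetate F8. Stille coupling with tributyl(1-ethoxyvinyl)stannane (PdCl2(PPh3)2, toluene, 100 °C) would give the A5-(1-ethoxyethenyl) triacetate F9, whose enol ether is hydrolysed by dilute HCl to 25.

**Step 10.**
- What may go wrong: over-lithiation by excess t-BuLi (ring A5 or benzyl ether positions), silylation on carbon to a silylketene, or hydrolysis of the acid-sensitive siloxyalkyne during isolation.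
- Fallback: Kowalski reaction of an arylacetate, setting out from aldehyde 5 and returning at 14. Wittig reaction of 5 with (methoxymethylene)triphenylphosphorane would give 1,3-bis(benzyloxy)-5-methoxy-2-(2-methoxyethenyl)-4-methylbenzene F10. Oxidation of the enol ether with pyridinium chlorochromate, [C5H5NH][CrO3Cl], gives methyl 2-[2,6-bis(benzyloxy)-4-methoxy-3-methylphenyl]acetate F11. Addition of LiCHBr2 (from CH2Br2 and lithium 2,2,6,6-tetramethylpiperidide) followed by n-BuLi rearranges it to the ynolate 13, which i-Pr3SiCl traps as 14. Enolisation of the arylacetate is the risk of this variant.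

**Step 2.**
- What may go wrong: over-methylation, methylation of an ortho hydroxyl, or C-methylation of the phloroglucinol anion.
- Fallback: Mitsunobu etherification of 3 with methanol (PPh3, diisopropyl azodicarboxylate), which engages only the hydroxyl not held in a hydrogen bond, leading from 3 to 4 without new intermediates.

## Further compounds

F1 | step 12 | [2,6-bis(benzyloxy)-4-methoxy-3-methylphenyl]methanol | OCc1c(OCc2ccccc2)c(C)c(OC)cc1OCc1ccccc1
F2 | step 12 | 2-{[2,6-bis(benzyloxy)-4-methoxy-3-methylphenyl]methyl}benzene-1,3,5-triol | Oc1cc(O)c(Cc2c(OCc3ccccc3)c(C)c(OC)cc2OCc2ccccc2)c(O)c1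
F3 | step 12 | 2-{[2,6-bis(benzyloxy)-4-methoxy-3-methylphenyl]methyl}benzene-1,3,5-triyl triacetate | CC(=O)Oc1cc(OC(C)=O)c(Cc2c(OCc3ccccc3)c(C)c(OC)cc2OCc2ccccc2)c(OC(C)=O)c1
F4 | step 12 | 2-{[2,6-bis(benzyloxy)-4-methoxy-3-methyl-5-(2-methylpropanoyl)phenyl]methyl}benzene-1,3,5-triyl triacetate | CC(=O)Oc1cc(OC(C)=O)c(Cc2c(OCc3ccccc3)c(C)c(OC)c(C(=O)C(C)C)c2OCc2ccccc2)c(OC(C)=O)c1
F5 | step 12 | 1-[2,4-bis(benzyloxy)-6-methoxy-5-methyl-3-[(2,4,6-trihydroxyphenyl)methyl]phenyl]-2-methylpropan-1-one | Oc1cc(O)c(Cc2c(OCc3ccccc3)c(C)c(OC)c(C(=O)C(C)C)c2OCc2ccccc2)c(O)c1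
F6 | step 18 | tri-O-benzyl ether of 26 (ring B 2,4,6-tris(benzyloxy), B1 H) | c1ccccc1COc1c(Cc2c(OCc3ccccc3)c(C)c(OC)c(C(=O)C(C)C)c2OCc2ccccc2)c(OCc2ccccc2)cc(OCc2ccccc2)c1Cc1c(OCc2ccccc2)c(C)c(OC)c(C(C)=O)c1OCc1ccccc1
F7 | step 18 | heptabenzyl ether of 30 | CC[C@@H](C)C(=O)c1c(OCc2ccccc2)c(Cc2c(OCc3ccccc3)c(C)c(OC)c(C(C)=O)c2OCc2ccccc2)c(OCc2ccccc2)c(Cc2c(OCc3ccccc3)c(C)c(OC)c(C(=O)C(C)C)c2OCc2ccccc2)c1OCc1ccccc1
F8 | step 15 | 2-{[2,6-bis(benzyloxy)-3-bromo-4-methoxy-5-methylphenyl]methyl}-4-{[2,6-bis(benzyloxy)-4-methoxy-3-methyl-5-(2-methylpropanoyl)phenyl]methyl}benzene-1,3,5-triyl triacetate | CC(=O)Oc1c(Cc2c(OCc3ccccc3)c(C)c(OC)c(C(=O)C(C)C)c2OCc2ccccc2)c(OC(C)=O)cc(OC(C)=O)c1Cc1c(OCc2ccccc2)c(C)c(OC)c(Br)c1OCc1ccccc1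
F9 | step 15 | 2-{[2,6-bis(benzyloxy)-3-(1-ethoxyethenyl)-4-methoxy-5-methylphenyl]methyl}-4-{[2,6-bis(benzyloxy)-4-methoxy-3-methyl-5-(2-methylpropanoyl)phenyl]methyl}benzene-1,3,5-triyl triacetate | CC(=O)Oc1c(Cc2c(OCc3ccccc3)c(C)c(OC)c(C(=O)C(C)C)c2OCc2ccccc2)c(OC(C)=O)cc(OC(C)=O)c1Cc1c(OCc2ccccc2)c(C)c(OC)c(C(=C)OCC)c1OCc1ccccc1
F10 | step 10 | 1,3-bis(benzyloxy)-5-methoxy-2-(2-methoxyethenyl)-4-methylbenzene (E/Z mixture) | COC=Cc1c(OCc2ccccc2)c(C)c(OC)cc1OCc1ccccc1
F11 | step 10 | methyl 2-[2,6-bis(benzyloxy)-4-methoxy-3-methylphenyl]acetate | COC(=O)Cc1c(OCc2ccccc2)c(C)c(OC)cc1OCc1ccccc1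
F0 | step 2 | none | none
A1 | alternative 1 | 1-(4,6-dihydroxy-2-methoxy-3-methylphenyl)ethan-1-one | CC(=O)c1c(OC)c(C)c(O)cc1O
A2 | alternative 1 | 1-methoxy-1,3-bis(trimethylsilyloxy)penta-1,3-diene | CC=C(O[Si](C)(C)C)C=C(OC)O[Si](C)(C)C
A3 | alternative 1 | 4-methoxybut-3-yn-2-one | COC#CC(C)=O
A4 | alternative 2 | 1-[2,4-dihydroxy-6-methoxy-5-methyl-3-[[2,4,6-tris(benzyloxy)phenyl]methyl]phenyl]-2-methylpropan-1-one | CC(C)C(=O)c1c(OC)c(C)c(O)c(Cc2c(OCc3ccccc3)cc(OCc3ccccc3)cc2OCc2ccccc2)c1O
A5 | alternative 2 | 4-methoxy-3-methyl-6-(propan-2-yl)-2H-pyran-2-one | COc1cc(C(C)C)oc(=O)c1C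
A6 | alternative 2 | methyl 3-[2,4,6-tris(benzyloxy)phenyl]propanoate | COC(=O)CCc1c(OCc2ccccc2)cc(OCc2ccccc2)cc1OCc1ccccc1
A7 | alternative 3 | 2-[(tert-butyldimethylsilyloxy)methyl]-5-methoxy-4-methyl-3-[tri(propan-2-yl)silyloxy]phenol | Oc1cc(OC)c(C)c(O[Si](C(C)C)(C(C)C)C(C)C)c1CO[Si](C)(C)C(C)(C)C
A8 | alternative 3 | 3-methoxy-2-methylcyclobut-2-en-1-one | COC1=C(C)C(=O)C1
A9 | alternative 3 | tert-butyl(dimethyl){[3-(tri(propan-2-yl)silyloxy)prop-2-yn-1-yl]oxy}silane | CC(C)[Si](OC#CCO[Si](C)(C)C(C)(C)C)(C(C)C)C(C)C
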